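Everything rests on opening the lactone ring (O1, carbonyl C2, C3, C4, C5) back to a four-membered ketone. O1 lies between C2 and the benzylic carbon C5 that carries ring B, which is precisely the site a Baeyer–Villiger oxidation fills in a 2-arylcyclobutanone. One operation thus makes O1–C2 and O1–C5, enlarges the carbocycle to the lactone and transfers the trans C4/C5 relationship unchanged. The substrate is the trans (2R,3R)-2-aryl-3-(silyloxymethyl)cyclobutanone, built by an auxiliary-controlled keteniminium–alkene [2+2] cycloaddition followed by base equilibration. Ring A is then attached at C3 as a benzylidene, and its hydrogenation sets the 3,4-cis centre.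

Key step: step 5

Conventions: TBS = tert-butyldimethylsilyl. Lactone numbering is O1, C2 (C=O), C3, C4, C5. Ring A is the aryl of the C3 benzyl group and ring B is the aryl on C5.

Stereochemical reading: the target is (3S,4S,5R). The C3 benzyl and C4 CH2OH groups are cis, and the C4 CH2OH group and ring B are trans. The matching cyclobutanone is (2R,3R) and the matching lactone is (4S,5R).

Assumption: the (2R,5R) enantiomer of the auxiliary is taken to deliver the (3R) cyclobutanone. The sense of induction has to be checked on the first batch, and the equally available (2S,5S)-amine replaces it in the same steps if the sense proves opposite.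

Step 1
Reactants: 1 homovanillic acid
Product: 2 TBS 2-[4-(TBS-oxy)-3-methoxyphenyl]acetate
Conditions: TBSCl (2.3 equiv), imidazole (5 equiv), DMF, rt
Reagents that add atoms: tert-butyldimethylsilyl chloride (TBSCl), CC(C)(C)[Si](C)(C)Cl
Why: Imidazole-promoted O-silylation caps the phenol and the acid together, and the silyl ester is kept because it feeds directly into a neutral acid chloride synthesis.

Step 2
Reactants: 2 TBS 2-[4-(TBS-oxy)-3-methoxyphenyl]acetate; 3 (2R,5R)-2,5-dimethylpyrrolidine
Product: 5 2-[4-(TBS-oxy)-3-methoxyphenyl]-1-[(2R,5R)-2,5-dimethylpyrrolidin-1-yl]ethan-1-one, via arylacetyl chloride 4 (not isolated)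
Conditions: (COCl)2, DMF (cat.), CH2Cl2, 0 °C → rt; evaporate; then 3, Et3N, CH2Cl2, 0 °C → rt
Reagents that add atoms: oxalyl chloride, O=C(Cl)C(=O)Cl (chlorine of intermediate 4 only; nothing remains in 5)
Why: The Vilsmeier-type chloroiminium salt turns a silyl ester into the acyl chloride without liberating HCl, and N-acylation with this reactive acyl donor overcomes the hindrance of the doubly α-branched amine without touching its stereocentres.

Step 3
Reactants: 5 arylacetamide of the auxiliary; 6 allyloxy-tert-butyldimethylsilane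
Product: 9 (3R)-2-[4-(TBS-oxy)-3-methoxyphenyl]-3-[(TBS-oxy)methyl]cyclobutan-1-one (mixture of C2 epimers), via keteniminium triflate 7 (not isolated), via cyclobutaniminium triflate 8 (not isolated)
Conditions: Tf2O (1.2 equiv), ClCH2CH2Cl, −20 °C; then 6 (3 equiv), 2,4,6-collidine (1.3 equiv), → 60 °C; then aq. NaHCO3, 40 °C
Reagents that add atoms: water, O (carbonyl oxygen of 9); triflic anhydride, O=S(=O)(OS(=O)(=O)C(F)(F)F)C(F)(F)F (triflate counter-ion of 7 and 8 only)
Why: O-Triflation of the tertiary amide and loss of the acidic benzylic proton give 7, which enters the known thermal keteniminium–alkene [2+2] cycloaddition with its central carbon bonding to the terminal CH2 of 6 and its aryl-bearing carbon to the internal CH (hence the 2-aryl-3-substituted pattern), the rotationally symmetric trans-dimethylpyrrolidine allowing only one keteniminium geometry and admitting one alkene face so that C3 is set as R, before hydrolysis of 8 frees the ketone and the recoverable amine.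

Step 4
Reactants: 9 cyclobutanone as mixture of C2 epimers
Product: 10 (2R,3R)-2-[4-(TBS-oxy)-3-methoxyphenyl]-3-[(TBS-oxy)methyl]cyclobutan-1-one (2,3-trans)
Conditions: DBU (0.2 equiv), dry CH2Cl2, rt
Reagents that add atoms: none
Why: Base-mediated epimerisation through the aryl-conjugated enolate exchanges only the acidic C2–H, and the 2,3-trans isomer is the thermodynamic sink, so C2 becomes R under the control of the fixed C3 centre.

Step 5
Reactants: 10 trans-(2R,3R)-cyclobutanone
Product: 12 (4S,5R)-5-[4-(TBS-oxy)-3-methoxyphenyl]-4-[(TBS-oxy)methyl]oxolan-2-one (4,5-trans), via Criegee adduct 11 (not isolated)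
Conditions: mCPBA (1.3 equiv), NaHCO3 (3 equiv), CH2Cl2, 0 °C
Reagents that add atoms: 3-chloroperbenzoic acid (mCPBA), OOC(=O)c1cccc(Cl)c1 (ring oxygen O1)
Why: The peracid adds to the strained carbonyl to give adduct 11, whose C1–C2 ring bond shifts onto the proximal peroxide oxygen as 3-chlorobenzoate leaves, which is the Baeyer–Villiger oxidation routinely used to turn 2-substituted cyclobutanones into γ-butyrolactones. The five-membered lactone arises by one-atom ring expansion of the carbocycle (1,2-shift of a ring bond onto oxygen) and not by closure of an open chain, and O1–C2 and O1–C5 are both made in this event. No stereocentre is created: the migrating carbon keeps its configuration, so (2R) becomes (5R), C4 is untouched and the trans relationship fixed in step 4 is carried over. The selectivity needed is migration of the aryl-bearing CH in preference to the ring CH2, and the substrate secures it because that carbon is secondary, benzylic and attached to a donor-substituted ring that stabilises the positive charge building up during the shift. Strain release lets the ketone react at 0 °C, ahead of any attack on the silylated guaiacyl ring, and NaHCO3 keeps 3-chlorobenzoic acid from ionising the new benzylic C5–O1 bond or loosening the silyl ethers.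

Step 6
Reactants: 13 vanillin
Product: 14 4-(TBS-oxy)-3-methoxybenzaldehyde
Conditions: TBSCl, imidazole, CH2Cl2, rt
Reagents that add atoms: tert-butyldimethylsilyl chloride (TBSCl), CC(C)(C)[Si](C)(C)Cl
Why: Imidazole-promoted O-silylation of the acidic phenol removes the only proton that would quench the enolate of the next step.

Step 7
Reactants: 12 (4S,5R)-lactone; 14 4-(TBS-oxy)-3-methoxybenzaldehyde
Product: 16 (3S,4S,5R)-3-{[4-(TBS-oxy)-3-methoxyphenyl](hydroxy)methyl}-5-[4-(TBS-oxy)-3-methoxyphenyl]-4-[(TBS-oxy)methyl]oxolan-2-one (3,4-trans; both carbinol epimers), via lithium enolate 15 (not isolated)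
Conditions: LiN(SiMe3)2 (1.1 equiv), THF, −78 °C; then 14, −78 °C; aq. NH4Cl
Reagents that add atoms: LiN(SiMe3)2, [Li]N([Si](C)(C)C)[Si](C)(C)C (lithium of intermediate 15 only; nothing remains in 16)
Why: Directed aldol addition of a lactone lithium enolate to a non-enolisable aldehyde is reliable here because no leaving group sits β to the enolate, the new bond forms anti to the C4 arm, and both new centres are erased in step 8 so their ratio does not matter.

Step 8
Reactants: 16 aldol adduct
Product: 18 (3E,4S,5R)-3-[4-(TBS-oxy)-3-methoxybenzylidene]-5-[4-(TBS-oxy)-3-methoxyphenyl]-4-[(TBS-oxy)methyl]oxolan-2-one, via mesylate 17 (not isolated)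
Conditions: MsCl, Et3N, CH2Cl2, 0 °C; then DBU, 0 °C → rt
Reagents that add atoms: methanesulfonyl chloride, CS(=O)(=O)Cl (mesyl group of intermediate 17 only; nothing remains in 18)
Why: Mesylation followed by E1cB elimination gives the aryl-conjugated exocyclic alkene with the E geometry favoured thermodynamically, and short exposure to dry DBU should leave the C4 and C5 centres and the aryl silyl ethers intact.

Step 9
Reactants: 18 (E)-benzylidene lactone
Product: 19 (3S,4S,5R)-3-[4-(TBS-oxy)-3-methoxybenzyl]-5-[4-(TBS-oxy)-3-methoxyphenyl]-4-[(TBS-oxy)methyl]oxolan-2-one (3,4-cis; 4,5-trans)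
Conditions: H2 (1 atm), 10% Pd/C, Ph2S (cat.), EtOAc, rt
Reagents that add atoms: none
Why: Heterogeneous catalytic hydrogenation adds H2 syn from the ring face away from the neighbouring C4 arm, which A(1,3) strain with the E-aryl group forces pseudoaxial, so C3–H ends trans and the benzyl group cis to that arm (3S), while the sulfide-moderated catalyst in EtOAc saturates alkenes but spares benzylic esters and silyl ethers, so C5–O1 should survive.

Step 10
Reactants: 19 tris-TBS lactone
Product: 20 (3S,4S,5R)-5-(4-hydroxy-3-methoxyphenyl)-3-(4-hydroxy-3-methoxybenzyl)-4-(hydroxymethyl)oxolan-2-one (target)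
Conditions: Et3N·3HF (excess), THF, 0 °C → rt
Reagents that add atoms: none
Why: Fluoride-induced Si–O cleavage with a weakly acidic, non-basic reagent removes all three silyl groups while avoiding enolisation at the kinetically set C3, acyl transfer to the freed primary hydroxyl and ionisation at benzylic C5.

Compound list
1 | homovanillic acid | COc1cc(CC(=O)O)ccc1O | starting material
2 | TBS 2-[4-(TBS-oxy)-3-methoxyphenyl]acetate | COc1cc(CC(=O)O[Si](C)(C)C(C)(C)C)ccc1O[Si](C)(C)C(C)(C)C | intermediate
3 | (2R,5R)-2,5-dimethylpyrrolidine | C[C@@H]1CC[C@@H](C)N1 | starting material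
4 | 2-[4-(TBS-oxy)-3-methoxyphenyl]acetyl chloride | COc1cc(CC(=O)Cl)ccc1O[Si](C)(C)C(C)(C)C | intermediate
5 | 2-[4-(TBS-oxy)-3-methoxyphenyl]-1-[(2R,5R)-2,5-dimethylpyrrolidin-1-yl]ethan-1-one | COc1cc(CC(=O)N2[C@H](C)CC[C@H]2C)ccc1O[Si](C)(C)C(C)(C)C | intermediate
6 | allyloxy-tert-butyldimethylsilane | C=CCO[Si](C)(C)C(C)(C)C | starting material
7 | (2R,5R)-1-{2-[4-(TBS-oxy)-3-methoxyphenyl]ethenylidene}-2,5-dimethylpyrrolidinium triflate | COc1cc(C=C=[N+]2[C@H](C)CC[C@H]2C)ccc1O[Si](C)(C)C(C)(C)C.[O-]S(=O)(=O)C(F)(F)F | intermediate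
8 | (2R,5R)-1-{(3R)-2-[4-(TBS-oxy)-3-methoxyphenyl]-3-[(TBS-oxy)methyl]cyclobutylidene}-2,5-dimethylpyrrolidinium triflate (C2 epimers) | C1C(=[N+]2[C@H](C)CC[C@H]2C)C(c3ccc(O[Si](C)(C)C(C)(C)C)c(OC)c3)[C@@H]1CO[Si](C)(C)C(C)(C)C.[O-]S(=O)(=O)C(F)(F)F | intermediate
9 | (3R)-2-[4-(TBS-oxy)-3-methoxyphenyl]-3-[(TBS-oxy)methyl]cyclobutan-1-one (C2 epimers) | C1C(=O)C(c2ccc(O[Si](C)(C)C(C)(C)C)c(OC)c2)[C@@H]1CO[Si](C)(C)C(C)(C)C | intermediate
10 | (2R,3R)-2-[4-(TBS-oxy)-3-methoxyphenyl]-3-[(TBS-oxy)methyl]cyclobutan-1-one (trans) | C1C(=O)[C@@H](c2ccc(O[Si](C)(C)C(C)(C)C)c(OC)c2)[C@@H]1CO[Si](C)(C)C(C)(C)C | intermediate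
11 | Criegee adduct: 1-hydroxy-1-(3-chlorobenzoylperoxy) derivative of 10 (C1 undefined) | C1C(O)(OOC(=O)c3cccc(Cl)c3)[C@@H](c2ccc(O[Si](C)(C)C(C)(C)C)c(OC)c2)[C@@H]1CO[Si](C)(C)C(C)(C)C | intermediate
12 | (4S,5R)-5-[4-(TBS-oxy)-3-methoxyphenyl]-4-[(TBS-oxy)methyl]oxolan-2-one (trans) | C1C(=O)O[C@@H](c2ccc(O[Si](C)(C)C(C)(C)C)c(OC)c2)[C@@H]1CO[Si](C)(C)C(C)(C)C | intermediate
13 | vanillin | COc1cc(C=O)ccc1O | starting material
14 | 4-(TBS-oxy)-3-methoxybenzaldehyde | COc1cc(C=O)ccc1O[Si](C)(C)C(C)(C)C | intermediate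
15 | lithium enolate of 12 | C1=C([O-])O[C@@H](c2ccc(O[Si](C)(C)C(C)(C)C)c(OC)c2)[C@@H]1CO[Si](C)(C)C(C)(C)C.[Li+] | intermediate
16 | (3S,4S,5R)-aldol adduct, 3,4-trans, carbinol epimers | OC(c1ccc(O[Si](C)(C)C(C)(C)C)c(OC)c1)[C@H]2C(=O)O[C@@H](c3ccc(O[Si](C)(C)C(C)(C)C)c(OC)c3)[C@@H]2CO[Si](C)(C)C(C)(C)C | intermediate
17 | methanesulfonate of 16 | CS(=O)(=O)OC(c1ccc(O[Si](C)(C)C(C)(C)C)c(OC)c1)[C@H]2C(=O)O[C@@H](c3ccc(O[Si](C)(C)C(C)(C)C)c(OC)c3)[C@@H]2CO[Si](C)(C)C(C)(C)C | intermediate
18 | (3E,4S,5R)-3-[4-(TBS-oxy)-3-methoxybenzylidene]-5-[4-(TBS-oxy)-3-methoxyphenyl]-4-[(TBS-oxy)methyl]oxolan-2-one | COc1cc(/C=C2/C(=O)O[C@@H](c3ccc(O[Si](C)(C)C(C)(C)C)c(OC)c3)[C@@H]2CO[Si](C)(C)C(C)(C)C)ccc1O[Si](C)(C)C(C)(C)C | intermediate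
19 | (3S,4S,5R)-3-[4-(TBS-oxy)-3-methoxybenzyl]-5-[4-(TBS-oxy)-3-methoxyphenyl]-4-[(TBS-oxy)methyl]oxolan-2-one | COc1cc(C[C@@H]2C(=O)O[C@@H](c3ccc(O[Si](C)(C)C(C)(C)C)c(OC)c3)[C@@H]2CO[Si](C)(C)C(C)(C)C)ccc1O[Si](C)(C)C(C)(C)C | intermediate
20 | (3S,4S,5R)-5-(4-hydroxy-3-methoxyphenyl)-3-(4-hydroxy-3-methoxybenzyl)-4-(hydroxymethyl)oxolan-2-one | COc1cc(C[C@@H]2C(=O)O[C@@H](c3ccc(O)c(OC)c3)[C@@H]2CO)ccc1O | target

Total step count: 10
Longest linear sequence: 9 (steps 1–5 and 7–10; step 6 is the side branch)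

Steps most likely to fail

1. Step 3.
- **What may go wrong:** The cycloaddition may be sluggish on a terminal alkene that the allylic oxygen deactivates. The electron-rich ring or a second amide molecule may attack the activated amide instead. Facial discrimination by the auxiliary may be incomplete.
- **Fallback:** The stereocentre is taken from the chiral pool and the four-membered ring is made by enlarging a three-membered one. The detour sets out from aldehyde 14 and comes back at cyclobutanone 9.
- Excess Ph3P=CH2 (from Ph3PCH3Br and n-BuLi, THF) and (R)-epichlorohydrin should react in one flask by epoxide opening, epoxide shift and 3-exo ring closure with inversion. This gives lithium [(S)-2-(triphenylphosphoranylidene)cyclopropyl]methanolate F1.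
- Wittig reaction of this ylide with 14 gives {(1R)-2-[4-(TBS-oxy)-3-methoxybenzylidene]cyclopropyl}methanol F2 as an E/Z mixture.
- TBSCl and imidazole convert it into its TBS ether F3.
- One equivalent of mCPBA (NaHCO3, CH2Cl2, 0 °C) epoxidises the strained styrene-type alkene to the 2-aryl-1-oxaspiro[2.2]pentane F4.
- This compound is expected to rearrange in the flask through the donor-stabilised benzylic cation, with a 1,2-shift of the more substituted cyclopropane carbon and retention there. The product is 9 with C3 already R, and step 4 follows unchanged.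

2. Step 9.
- **What may go wrong:** Hydrogen may be delivered from the wrong face, because ring B at C5 partly covers the face that should be open. The benzylic C5–O1 bond may be cleaved by hydrogenolysis. Uptake of the hindered trisubstituted alkene on the moderated catalyst may be slow.
- **Fallback:** The C3–carbon bond is made by alkylation and the cis relationship by kinetic protonation, so no hydrogenation is needed. The detour sets out from lactone 12 and aldehyde 14 and comes back at 19.
- NaBH4 (MeOH, 0 °C) reduces 14 to 4-(TBS-oxy)-3-methoxybenzyl alcohol F5. PBr3 (Et2O, 0 °C) then gives 4-(TBS-oxy)-3-methoxybenzyl bromide F6, which is used at once.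
- Enolate 15, generated as in step 7, is alkylated by the bromide anti to the C4 arm to give the (3R,4S,5R) 3,4-trans benzyl lactone F7.
- LiN(i-Pr)2 (THF, −78 °C) converts it into the planar lithium enolate F8.
- A hindered proton source (2,6-di-tert-butyl-4-methylphenol, −78 °C) should deliver the proton to the face away from the C4 arm. That places the benzyl group cis and gives 19, and unconverted trans material can be resubmitted.

3. Step 5.
- **What may go wrong:** The ring CH2 may migrate in competition with the benzylic carbon. The peracid may oxidise the donor-substituted ring B. Acid may ionise the new benzylic C–O bond, with erosion of the trans relationship.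
- **Fallback:** The lactone is made by aldol addition and closure of an open chain instead of ring expansion. The detour sets out from aldehyde 14 and comes back at lactone 12.
- (R)-4-Benzyl-1,3-oxazolidin-2-one is N-acylated (n-BuLi, THF, −78 °C; methyl 4-chloro-4-oxobutanoate) to (4R)-4-benzyl-3-(4-methoxy-4-oxobutanoyl)-1,3-oxazolidin-2-one F9.
- Evans syn-aldol addition to 14 (Bu2BOTf, Et3N, CH2Cl2, −78 → 0 °C) gives the (R,R) syn-aldol adduct F10.
- Its secondary hydroxyl closes onto the methyl ester, on work-up or with catalytic pyridinium p-toluenesulfonate, to give the trans lactone imide F11.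
- NaBH4 in THF/H2O (0 °C) reduces the exocyclic imide carbonyl in preference to the lactone. This gives (4S,5R)-5-[4-(TBS-oxy)-3-methoxyphenyl]-4-(hydroxymethyl)oxolan-2-one F12 and returns the auxiliary.
- TBSCl and imidazole then give 12.

Further compounds
F1 | step 3 | lithium [(S)-2-(triphenylphosphoranylidene)cyclopropyl]methanolate | [Li+].[O-]C[C@@H]1CC1=P(c2ccccc2)(c2ccccc2)c2ccccc2
F2 | step 3 | {(1R)-2-[4-(TBS-oxy)-3-methoxybenzylidene]cyclopropyl}methanol (E/Z mixture) | COc1cc(C=C2C[C@H]2CO)ccc1O[Si](C)(C)C(C)(C)C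
F3 | step 3 | TBS ether of F2 | COc1cc(C=C2C[C@H]2CO[Si](C)(C)C(C)(C)C)ccc1O[Si](C)(C)C(C)(C)C
F4 | step 3 | 2-[4-(TBS-oxy)-3-methoxyphenyl]-4-[(TBS-oxy)methyl]-1-oxaspiro[2.2]pentane (epoxide centres undefined) | COc1cc(C2OC23C[C@H]3CO[Si](C)(C)C(C)(C)C)ccc1O[Si](C)(C)C(C)(C)C
F5 | step 9 | 4-(TBS-oxy)-3-methoxybenzyl alcohol | COc1cc(CO)ccc1O[Si](C)(C)C(C)(C)C
F6 | step 9 | 4-(TBS-oxy)-3-methoxybenzyl bromide | COc1cc(CBr)ccc1O[Si](C)(C)C(C)(C)C
F7 | step 9 | (3R,4S,5R)-3-[4-(TBS-oxy)-3-methoxybenzyl]-5-[4-(TBS-oxy)-3-methoxyphenyl]-4-[(TBS-oxy)methyl]oxolan-2-one (3,4-trans) | COc1cc(C[C@H]2C(=O)O[C@@H](c3ccc(O[Si](C)(C)C(C)(C)C)c(OC)c3)[C@@H]2CO[Si](C)(C)C(C)(C)C)ccc1O[Si](C)(C)C(C)(C)C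
F8 | step 9 | lithium enolate of F7 | COc1cc(CC2=C([O-])O[C@@H](c3ccc(O[Si](C)(C)C(C)(C)C)c(OC)c3)[C@@H]2CO[Si](C)(C)C(C)(C)C)ccc1O[Si](C)(C)C(C)(C)C.[Li+]
F9 | step 5 | (4R)-4-benzyl-3-(4-methoxy-4-oxobutanoyl)-1,3-oxazolidin-2-one | COC(=O)CCC(=O)N1[C@H](Cc2ccccc2)COC1=O
F10 | step 5 | methyl (3R)-3-{(R)-[4-(TBS-oxy)-3-methoxyphenyl](hydroxy)methyl}-4-[(4R)-4-benzyl-2-oxo-1,3-oxazolidin-3-yl]-4-oxobutanoate | COC(=O)C[C@@H](C(=O)N1[C@H](Cc2ccccc2)COC1=O)[C@@H](O)c3ccc(O[Si](C)(C)C(C)(C)C)c(OC)c3
F11 | step 5 | (4R)-4-benzyl-3-{[(2R,3R)-2-[4-(TBS-oxy)-3-methoxyphenyl]-5-oxooxolan-3-yl]carbonyl}-1,3-oxazolidin-2-one | C1C(=O)O[C@@H](c2ccc(O[Si](C)(C)C(C)(C)C)c(OC)c2)[C@@H]1C(=O)N3[C@H](Cc4ccccc4)COC3=O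
F12 | step 5 | (4S,5R)-5-[4-(TBS-oxy)-3-methoxyphenyl]-4-(hydroxymethyl)oxolan-2-one | C1C(=O)O[C@@H](c2ccc(O[Si](C)(C)C(C)(C)C)c(OC)c2)[C@@H]1CO
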